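**Plan**
- Retrosynthesis: the three benzyl ethers and the 7-O–S bond are cut last, then C4–C4a of ring C (intramolecular Friedel–Crafts acylation), then the O1–C2 vinyl ether bond (phenoxide plus ynoate).
- This leaves a symmetric ring A phenol and a ring B arylpropiolate, whose C2–C3 and C3–C4 bonds come from a Corey–Fuchs homologation and carboxylation.
- Enabling feature: C4a of ring A lies ortho to O1 and to the C5 oxygen and para to the C7 oxygen, and the 3,4,5-trioxygenated phenyl ether has two identical ortho carbons, so acylation can only give the 5,6,7-pattern.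
- Forward: rings A and B are bought as benzaldehydes and joined through O1–C2, ring C is closed at C4–C4a, deallylation frees 5-OH and 7-OH, the chelated 5-OH stays out of the sulfation, and hydrogenolysis unveils the other phenols.
- Stereochemistry: the target has no stereocentre; the only stereo element, the Z alkene of the acrylic acid, comes from anti addition to the alkyne and is consumed on ring closure.

Key step: step 8

Remark on the chemistry: sulfate monoesters 17 and 18 are drawn as free hydrogen sulfates but would be handled as sodium salts, since the free acids solvolyse easily; flavone numbering (O1, C2 to C8a, ring B primed) is used throughout.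

Step 1
Reactants: 1 3,4,5-trihydroxybenzaldehyde; 2 benzyl bromide
Product: 3 4-(benzyloxy)-3,5-dihydroxybenzaldehyde
Conditions: BnBr (1.0 equiv), NaHCO3, NaI (cat.), DMF, 40 °C, argon
Reagents that add atoms: none
Why: Williamson etherification under bicarbonate control, in which only the 4-OH (para to the formyl group and therefore the most acidic) is ionised, as in the 4-O-selective benzylation of 3,4-dihydroxybenzaldehyde and of gallate esters.

Step 2
Reactants: 3 4-(benzyloxy)-3,5-dihydroxybenzaldehyde; 4 allyl bromide
Product: 5 3,5-bis(allyloxy)-4-(benzyloxy)benzaldehyde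
Conditions: allyl bromide (2.5 equiv), K2CO3 (2.5 equiv), DMF, 50 °C
Reagents that add atoms: allyl bromide, C=CCBr
Why: Double Williamson allylation in which each of the two remaining, equivalent phenols takes up one molecule of allyl bromide (two molecules of 4 in all), so no selectivity is required.

Step 3
Reactants: 5 3,5-bis(allyloxy)-4-(benzyloxy)benzaldehyde
Product: 7 3,5-bis(allyloxy)-4-(benzyloxy)phenol, via aryl formate 6 (not isolated)
Conditions: 30% aq. H2O2, H2SO4 (cat.), MeOH, rt
Reagents that add atoms: hydrogen peroxide, OO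
Why: Acid-catalysed Dakin (Baeyer–Villiger type) oxidation in which the electron-rich aryl group with its para benzyloxy substituent migrates to oxygen and the formate is methanolysed in the same flask, while aqueous H2O2 does not epoxidise the allyl groups.

Step 4
Reactants: 8 3,4-bis(benzyloxy)benzaldehyde
Product: 9 1,2-bis(benzyloxy)-4-(2,2-dibromoethenyl)benzene
Conditions: CBr4, PPh3, CH2Cl2, 0 °C
Reagents that add atoms: carbon tetrabromide, BrC(Br)(Br)Br
Why: First stage of the Corey–Fuchs reaction, a Wittig-type dibromo-olefination of an aromatic aldehyde that leaves benzyl ethers untouched.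

Step 5
Reactants: 9 1,2-bis(benzyloxy)-4-(2,2-dibromoethenyl)benzene
Product: 11 methyl 3-[3,4-bis(benzyloxy)phenyl]prop-2-ynoate, via lithium acetylide 10 (not isolated)
Conditions: n-BuLi (2.1 equiv), THF, −78 °C; then ClCO2Me, −78 °C to rt
Reagents that add atoms: methyl chloroformate, COC(=O)Cl
Why: Second stage of the Corey–Fuchs reaction, in which bromine–lithium exchange and Fritsch–Buttenberg–Wiechell rearrangement give the alkyne, which is deprotonated to the acetylide and C-acylated by the chloroformate.

Step 6
Reactants: 7 3,5-bis(allyloxy)-4-(benzyloxy)phenol; 11 methyl 3-[3,4-bis(benzyloxy)phenyl]prop-2-ynoate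
Product: 12 methyl (2Z)-3-[3,5-bis(allyloxy)-4-(benzyloxy)phenoxy]-3-[3,4-bis(benzyloxy)phenyl]prop-2-enoate
Conditions: K2CO3 (0.5 equiv), DMF, 80 °C, argon
Reagents that add atoms: none
Why: Base-mediated oxa-Michael addition of the phenoxide to the β-carbon of the ynoate (first stage of the Ruhemann flavone synthesis), where anti addition places the aryloxy group cis to the ester (Z), the isomer that also keeps the ester trans to the aryl group.

Step 7
Reactants: 12 methyl (2Z)-3-[3,5-bis(allyloxy)-4-(benzyloxy)phenoxy]-3-[3,4-bis(benzyloxy)phenyl]prop-2-enoate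
Product: 13 (2Z)-3-[3,5-bis(allyloxy)-4-(benzyloxy)phenoxy]-3-[3,4-bis(benzyloxy)phenyl]prop-2-enoic acid
Conditions: LiOH·H2O, THF/MeOH/H2O, 40 °C; then cold 1 M HCl to pH 3
Reagents that add atoms: lithium hydroxide, [Li+].[OH-]
Why: Saponification of the methyl ester, where the carboxylate formed is deactivated towards conjugate displacement of the aryloxy group and brief cold acidification spares the enol ether.

Step 8
Reactants: 13 (2Z)-3-[3,5-bis(allyloxy)-4-(benzyloxy)phenoxy]-3-[3,4-bis(benzyloxy)phenyl]prop-2-enoic acid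
Product: 15 5,7-bis(allyloxy)-6-(benzyloxy)-2-[3,4-bis(benzyloxy)phenyl]-4H-chromen-4-one, via mixed trifluoroacetic anhydride 14 (not isolated)
Conditions: (CF3CO)2O (2 equiv), CH2Cl2, 0 °C to rt
Reagents that add atoms: none
Why: Trifluoroacetic anhydride converts the acid into mixed anhydride 14, which ionises to an oxygen-stabilised acylium ion that attacks C4a of ring A, and loss of the proton from the arenium ion gives the pyranone. The closest known reaction type is the ring-closing stage of the Ruhemann flavone synthesis, an intramolecular Friedel–Crafts acylation of a β-aryloxycinnamic acid, here in its mild anhydride-activated form. Ring C closes by a six-membered electrophilic aromatic substitution that forms C4–C4a, formally a 6-exo attack of the arene on the acyl carbon. No stereocentre is created and the Z geometry of the alkene disappears into the ring. The step needs acylation of ring A and not of ring B (indenone formation): C4a is ortho to O1 and the C5 oxygen and para to the C7 oxygen, the two ortho carbons of the symmetric aryl ether are identical, the Z geometry holds the acyl carbon over them, and any E acid should equilibrate through reversible protonation at the α-carbon by the trifluoroacetic acid formed. The tetra-oxygenated ring is nucleophilic enough that no Lewis acid is needed, so the allyl and benzyl ethers should survive.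

Step 9
Reactants: 15 5,7-bis(allyloxy)-6-(benzyloxy)-2-[3,4-bis(benzyloxy)phenyl]-4H-chromen-4-one
Product: 16 6-(benzyloxy)-2-[3,4-bis(benzyloxy)phenyl]-5,7-dihydroxy-4H-chromen-4-one
Conditions: Pd(PPh3)4 (5 mol%), morpholine, THF, rt
Reagents that add atoms: none
Why: Tsuji–Trost deallylation in which zerovalent palladium ionises both aryl allyl ethers to π-allyl complexes that morpholine captures, leaving the benzyl ethers and the flavone core untouched.

Step 10
Reactants: 16 6-(benzyloxy)-2-[3,4-bis(benzyloxy)phenyl]-5,7-dihydroxy-4H-chromen-4-one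
Product: 17 6-(benzyloxy)-2-[3,4-bis(benzyloxy)phenyl]-5-hydroxy-4-oxo-4H-chromen-7-yl hydrogen sulfate
Conditions: SO3·pyridine (3 equiv), pyridine, rt; aqueous NaHCO3 work-up
Reagents that add atoms: sulfur trioxide pyridine complex, O=S(=O)([O-])[n+]1ccccc1
Why: O-Sulfation of a phenol with an amine–SO3 complex, where the 5-OH is locked in a hydrogen bond to the C4 carbonyl and is far less nucleophilic, so only the 7-OH should react.

Step 11
Reactants: 17 6-(benzyloxy)-2-[3,4-bis(benzyloxy)phenyl]-5-hydroxy-4-oxo-4H-chromen-7-yl hydrogen sulfate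
Product: 18 6-hydroxyluteolin 7-sulfate, 2-(3,4-dihydroxyphenyl)-5,6-dihydroxy-4-oxo-4H-chromen-7-yl hydrogen sulfate
Conditions: H2 (1 atm), Pd/C (10% palladium on carbon), MeOH/THF, rt, on the sodium salt
Reagents that add atoms: none
Why: Catalytic hydrogenolysis of the three benzyl ethers at atmospheric pressure, neutral conditions that aryl sulfate salts and the flavone C2–C3 double bond are known to tolerate.

**Compound list**
1 | 3,4,5-trihydroxybenzaldehyde | O=Cc1cc(O)c(O)c(O)c1 | starting material
2 | benzyl bromide | BrCc1ccccc1 | starting material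
3 | 4-(benzyloxy)-3,5-dihydroxybenzaldehyde | O=Cc1cc(O)c(OCc2ccccc2)c(O)c1 | intermediate
4 | allyl bromide | C=CCBr | starting material
5 | 3,5-bis(allyloxy)-4-(benzyloxy)benzaldehyde | O=Cc1cc(OCC=C)c(OCc2ccccc2)c(OCC=C)c1 | intermediate
6 | 3,5-bis(allyloxy)-4-(benzyloxy)phenyl formate | O=COc1cc(OCC=C)c(OCc2ccccc2)c(OCC=C)c1 | intermediate
7 | 3,5-bis(allyloxy)-4-(benzyloxy)phenol | Oc1cc(OCC=C)c(OCc2ccccc2)c(OCC=C)c1 | intermediate
8 | 3,4-bis(benzyloxy)benzaldehyde | O=Cc1ccc(OCc2ccccc2)c(OCc2ccccc2)c1 | starting material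
9 | 1,2-bis(benzyloxy)-4-(2,2-dibromoethenyl)benzene | BrC(Br)=Cc1ccc(OCc2ccccc2)c(OCc2ccccc2)c1 | intermediate
10 | lithium [3,4-bis(benzyloxy)phenyl]acetylide | [Li]C#Cc1ccc(OCc2ccccc2)c(OCc2ccccc2)c1 | intermediate
11 | methyl 3-[3,4-bis(benzyloxy)phenyl]prop-2-ynoate | COC(=O)C#Cc1ccc(OCc2ccccc2)c(OCc2ccccc2)c1 | intermediate
12 | methyl (2Z)-3-[3,5-bis(allyloxy)-4-(benzyloxy)phenoxy]-3-[3,4-bis(benzyloxy)phenyl]prop-2-enoate | COC(=O)/C=C(\Oc1cc(OCC=C)c(OCc2ccccc2)c(OCC=C)c1)c1ccc(OCc2ccccc2)c(OCc2ccccc2)c1 | intermediate
13 | (2Z)-3-[3,5-bis(allyloxy)-4-(benzyloxy)phenoxy]-3-[3,4-bis(benzyloxy)phenyl]prop-2-enoic acid | OC(=O)/C=C(\Oc1cc(OCC=C)c(OCc2ccccc2)c(OCC=C)c1)c1ccc(OCc2ccccc2)c(OCc2ccccc2)c1 | intermediate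
14 | (2Z)-3-[3,5-bis(allyloxy)-4-(benzyloxy)phenoxy]-3-[3,4-bis(benzyloxy)phenyl]prop-2-enoic trifluoroacetic anhydride | O=C(OC(=O)C(F)(F)F)/C=C(\Oc1cc(OCC=C)c(OCc2ccccc2)c(OCC=C)c1)c1ccc(OCc2ccccc2)c(OCc2ccccc2)c1 | intermediate
15 | 5,7-bis(allyloxy)-6-(benzyloxy)-2-[3,4-bis(benzyloxy)phenyl]-4H-chromen-4-one | O=c1cc(-c2ccc(OCc3ccccc3)c(OCc3ccccc3)c2)oc2cc(OCC=C)c(OCc3ccccc3)c(OCC=C)c12 | intermediate
16 | 6-(benzyloxy)-2-[3,4-bis(benzyloxy)phenyl]-5,7-dihydroxy-4H-chromen-4-one | O=c1cc(-c2ccc(OCc3ccccc3)c(OCc3ccccc3)c2)oc2cc(O)c(OCc3ccccc3)c(O)c12 | intermediate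
17 | 6-(benzyloxy)-2-[3,4-bis(benzyloxy)phenyl]-5-hydroxy-4-oxo-4H-chromen-7-yl hydrogen sulfate | O=c1cc(-c2ccc(OCc3ccccc3)c(OCc3ccccc3)c2)oc2cc(OS(=O)(=O)O)c(OCc3ccccc3)c(O)c12 | intermediate
18 | 6-hydroxyluteolin 7-sulfate | O=c1cc(-c2ccc(O)c(O)c2)oc2cc(OS(=O)(=O)O)c(O)c(O)c12 | target

**Step count**
Total: 11 steps. Longest linear sequence: 9 steps (steps 1–3, then 6–11); the ring B branch (steps 4–5) joins at step 6.

**Steps most likely to fail**

Step 8. The acid formed in the flask may strip or shift allyl and benzyl ethers, ring A may be trifluoroacetylated, or the enol ether may be cleaved before the acylium ion closes. The fallback forms the same C4–C4a bond with reversed polarity and no acid. It sets out from phenol 7: iodination ortho to the hydroxyl (N-iodosuccinimide, MeCN, 0 °C) should give 3,5-bis(allyloxy)-4-(benzyloxy)-2-iodophenol F1. Addition of this phenol to ynoate 11 under the conditions of step 6 should give methyl (2Z)-3-[3,5-bis(allyloxy)-4-(benzyloxy)-2-iodophenoxy]-3-[3,4-bis(benzyloxy)phenyl]prop-2-enoate F2. Iodine–magnesium exchange with i-PrMgCl·LiCl (THF, −30 °C) would give the corresponding arylmagnesium chloride F3, which on warming should attack the neighbouring ester in a Parham-type cycloacylation and expel methoxide. The fallback rejoins the route at flavone 15.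

Step 6. Conjugate addition to an ynoate deactivated by the electron-rich ring B may be sluggish, and prolonged heating may erode the Z geometry or cause transesterification by the phenoxide. The fallback sets out from ynoate 11: anti hydroiodination (NaI, AcOH, 80 °C) should give methyl (2Z)-3-[3,4-bis(benzyloxy)phenyl]-3-iodoprop-2-enoate F4. An Ullmann-type vinylic C–O coupling of this iodide with phenol 7 (CuI, N,N-dimethylglycine, Cs2CO3, dioxane, 90 °C), which proceeds with retention of alkene geometry, should then give ester 12, where the route is rejoined.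

Step 11. The sulfate may be lost by acid-catalysed solvolysis during hydrogenolysis or isolation, debenzylation of the very polar salt may stall, and the C2–C3 double bond may be over-reduced on long exposure. The fallback sets out from diol 16: sulfation with 2,2,2-trichloroethyl chlorosulfate (NEt3, DMAP, THF, rt) should give the neutral, chromatographable 6-(benzyloxy)-2-[3,4-bis(benzyloxy)phenyl]-5-hydroxy-4-oxo-4H-chromen-7-yl 2,2,2-trichloroethyl sulfate F5. Transfer hydrogenolysis (Pd/C, HCO2NH4, MeOH, rt) should then remove the trichloroethyl group and the three benzyl ethers together in a buffered medium. The fallback rejoins the route at target 18, obtained as its ammonium salt.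

**Further compounds**
F1 | step 8 | 3,5-bis(allyloxy)-4-(benzyloxy)-2-iodophenol | Oc1cc(OCC=C)c(OCc2ccccc2)c(OCC=C)c1I
F2 | step 8 | methyl (2Z)-3-[3,5-bis(allyloxy)-4-(benzyloxy)-2-iodophenoxy]-3-[3,4-bis(benzyloxy)phenyl]prop-2-enoate | COC(=O)/C=C(\Oc1cc(OCC=C)c(OCc2ccccc2)c(OCC=C)c1I)c1ccc(OCc2ccccc2)c(OCc2ccccc2)c1
F3 | step 8 | arylmagnesium chloride derived from F2 (MgCl in place of iodine) | COC(=O)/C=C(\Oc1cc(OCC=C)c(OCc2ccccc2)c(OCC=C)c1[Mg]Cl)c1ccc(OCc2ccccc2)c(OCc2ccccc2)c1
F4 | step 6 | methyl (2Z)-3-[3,4-bis(benzyloxy)phenyl]-3-iodoprop-2-enoate | COC(=O)/C=C(\I)c1ccc(OCc2ccccc2)c(OCc2ccccc2)c1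
F5 | step 11 | 6-(benzyloxy)-2-[3,4-bis(benzyloxy)phenyl]-5-hydroxy-4-oxo-4H-chromen-7-yl 2,2,2-trichloroethyl sulfate | O=c1cc(-c2ccc(OCc3ccccc3)c(OCc3ccccc3)c2)oc2cc(OS(=O)(=O)OCC(Cl)(Cl)Cl)c(OCc3ccccc3)c(O)c12
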